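The data are simulated with constants of no real substance, and the scatter is random.

Thursday's flask was charged with half the coupling partner of Saturday's and came to rest with about half of its target. We carry one number from it, the resting ratio: target over isomer of the product, summed over Thursday's readings, 2.31.

| setting | Saturday's | Thursday's | flask |
|---|---|---|---|
| starting material | 0.12 M | 0.12 M | 0.12 M |
| coupling partner | 0.096 M | 0.048 M | 0.0960 M |
| remark | the very flask that is asked about, followed so far | run made earlier |  |
| time |  |  | 8.0 d |

- Saturday's (time / h: target / %, isomer of the product / %, starting material / %): 2.00: 27.9, 11.8, 50.3; 6.00: 39.9, 17.4, 35.8; 10.0: 43.4, 18.2, 33.2; 15.0: 44.1, 18.6, 31.4; 25.0: 44.1, 19.0, 31.6; 30.0: 43.8, 19.0, 31.1; 40.0: 43.4, 19.0, 30.8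
- Thursday's (time / d: target / %, isomer of the product / %, starting material / %): 0.250: 23.1, 10.1, 63.4; 0.417: 23.8, 10.1, 62.5; 0.625: 24.0, 10.5, 62.2; 0.833: 24.7, 10.4, 62.8; 1.25: 23.5, 10.6, 62.2; 2.00: 23.8, 10.7, 63.3; 3.00: 24.1, 9.8, 62.4

(readings scatter by 0.3 percentage points)

1. ratio of target to isomer of the product at 15 min
2. ratio of target to isomer of the product at 6.0 h
3. ratio of target to isomer of the product at 8.0 d
4. which of target and isomer of the product there is more of at 8.0 d

- what was read earlier has a scatter of 0.3 percentage points, one standard deviation

Take the rate first, in Saturday's flask. Starting material goes at 0.0298 M h⁻¹ up to 2.00 h, then 0.00435 M h⁻¹ up to 6.00 h, then 7.80 × 10⁻⁴ M h⁻¹ up to 10.0 h. Taking each of the last two spans at the mean of its two end readings, starting material falls from one span to the next by a factor 1.25, and coupling partner, counted one for one, by 1.59, together 1.98. The measured rate drops by 5.58, more than those two factors give, so we suspect that coupling partner also leaves by a second path. The slowing accumulates until starting material barely moves: it reads 31.4% at 15.0 h and 30.8% at 40.0 h.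

Here control changes hands. While coupling feeds the products, we expect the ratio to carry the split of the feed; once the feed has stopped, we expect any change to come from exchange between them. The ratio reads 2.36 at 2.00 h in Saturday's flask, close to the resting ratio. Thursday's flask reads 2.31 over 0.250 d to 0.625 d and 2.30 over 1.25 d to 3.00 d. So we commit to the resting ratio, 2.31, at the asked times, with target ahead.

The forecast gives 2.35, 2.32 and 1.8, with target ahead, and parts from our reckoning at the last time by “Extrapolating first-order target-to-isomer leakage”.

The flask gives 2.43, 2.38 and 2.34, with 44.2% target against 18.9% isomer of the product.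

    intermediate ⇌ isomer of the product (K = 3.16, k = 0.626 h⁻¹)
    intermediate ⇌ target (K = 7.40, k = 1.52 h⁻¹)
    starting material + coupling partner → intermediate + by-product (k = 7.07 M⁻¹ h⁻¹)
    2 coupling partner → homo dimer (k = 1.07 M⁻¹ h⁻¹)

A run of this flask without the way back from isomer of the product to intermediate turns the lead, its ratio at 8.0 d falling from 2.34 to 1.63 × 10⁻⁵, so the ratio at rest in this flask stands under thermodynamic rather than kinetic control. In the flask, target returns through intermediate with a half-life of 0.14 d, far shorter than 8.0 d. The neighbouring flask with 0.16 M of coupling partner ends at 62.6% target and 26.7% isomer of the product, a ratio of 2.34, close to the resting ratio.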